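**Strategy.** The dimer is cut at C4(upper)–C6(lower) into two all-cis flavan-3,4-diol monomers that differ only in ring B and both come from one anti-aldol thioester. In each, the pyran ring is closed last: an open α-benzyloxy-β-silyloxy 2-hydroxyaryl ketone is cyclised and reduced in one operation (hemiketal, 2-aryl oxocarbenium ion, silane), forming O1–C2 and setting C2. The step exploits two features of ring C of the lower unit: C2 is benzylic to catechol ring B and acetal-like through O1 of ring A, so it can be carried as a ketone; and H-2 lies trans to the cis oxygens on C3 and C4, so hydride enters anti to both.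

Key step: step 9

Remark: "upper unit" is the 4-hydroxyphenyl flavan bonded through its C4, "lower unit" the catechol-bearing flavan-3,4-diol bonded through its C6; flavan numbering and rings A, B, C are used throughout.

Assumption: the (S)-diamine in step 5 is taken to give the (2R,3R) adduct; if the sense of induction is the opposite, the (R)-diamine is used and nothing else changes.

Step 1
Reactants: 1 2,3,4-trihydroxybenzaldehyde
Product: 2 3,4-bis(benzyloxy)-2-hydroxybenzaldehyde
Conditions: BnBr (2.05 equiv), K2CO3 (2.1 equiv), DMF, 0 °C → rt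
Reagents that add atoms: benzyl bromide, BrCc1ccccc1
Why: Williamson etherification; the 2-hydroxyl is held in a hydrogen bond to the formyl group and its phenoxide is the poorest nucleophile, so benzylation should stop after the 4- and 3-hydroxyls.

Step 2
Reactants: 2 3,4-bis(benzyloxy)-2-hydroxybenzaldehyde
Product: 3 3,4-bis(benzyloxy)-2-[(tert-butyldimethylsilyl)oxy]benzaldehyde
Conditions: tBuMe2SiCl, imidazole, DMF, rt
Reagents that add atoms: tert-butyldimethylsilyl chloride, CC(C)(C)[Si](C)(C)Cl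
Why: Imidazole-promoted silylation masks the future O1 until ring closure and removes the acidic phenol before the Lewis-acid aldol.

Step 3
Reactants: 4 (benzyloxy)acetyl chloride; 5 ethanethiol
Product: 6 S-ethyl 2-(benzyloxy)ethanethioate
Conditions: pyridine, CH2Cl2, 0 °C
Reagents that add atoms: none
Why: S-acylation of the thiol gives the thioester needed both for the tin-mediated aldol and for the later thioester–organozinc coupling.

Step 4
Reactants: 6 S-ethyl 2-(benzyloxy)ethanethioate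
Product: 8 [2-(benzyloxy)-1-(ethylsulfanyl)ethenyl]oxy(trimethyl)silane with benzyloxy cis to silyloxy, via lithium enolate 7 (not isolated)
Conditions: LiN(iPr)2, Me3SiCl, THF, −78 °C
Reagents that add atoms: chlorotrimethylsilane, C[Si](C)(C)Cl
Why: Lithium-chelated enolisation (benzyloxy and enolate oxygens on one lithium) followed by O-silylation in situ should give the ketene silyl thioacetal geometry required for anti selectivity.

Step 5
Reactants: 3 3,4-bis(benzyloxy)-2-[(tert-butyldimethylsilyl)oxy]benzaldehyde; 8 ketene silyl thioacetal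
Product: 9 S-ethyl (2R,3R)-2-(benzyloxy)-3-{3,4-bis(benzyloxy)-2-[(tert-butyldimethylsilyl)oxy]phenyl}-3-hydroxypropanethioate
Conditions: Sn(OTf)2 (1.1 equiv), (S)-1-methyl-2-(piperidin-1-ylmethyl)pyrrolidine (1.2 equiv), Bu2Sn(OAc)2 (1.1 equiv), CH2Cl2, −78 °C; aq NaHCO3
Reagents that add atoms: none
Why: Mukaiyama aldol addition under a chiral divalent-tin Lewis acid; coordination of the benzyloxy oxygen to tin in an open transition state should give the anti adduct and the proline-derived diamine selects the aldehyde face, so the future C3 and C4 of both flavan units are set here.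

Step 6
Reactants: 9 anti aldol adduct
Product: 10 S-ethyl (2R,3R)-2-(benzyloxy)-3-{3,4-bis(benzyloxy)-2-[(tert-butyldimethylsilyl)oxy]phenyl}-3-[(tert-butyldimethylsilyl)oxy]propanethioate
Conditions: tBuMe2SiOTf, 2,6-lutidine, CH2Cl2, −78 → 0 °C
Reagents that add atoms: tert-butyldimethylsilyl trifluoromethanesulfonate, CC(C)(C)[Si](C)(C)OS(=O)(=O)C(F)(F)F
Why: Silylation of the secondary alcohol blocks retro-aldol cleavage and later ionisation at this electron-rich benzylic carbon.

Step 7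
Reactants: 10 bis-silylated thioester; 11 1,2-bis(benzyloxy)-4-bromobenzene
Product: 14 (2R,3R)-2-(benzyloxy)-3-{3,4-bis(benzyloxy)-2-[(tert-butyldimethylsilyl)oxy]phenyl}-1-[3,4-bis(benzyloxy)phenyl]-3-[(tert-butyldimethylsilyl)oxy]propan-1-one, via arylmagnesium bromide 12 (not isolated), via arylzinc bromide 13 (not isolated)
Conditions: 11, Mg, THF, 40 °C; ZnBr2, 0 °C; then 10, PdCl2(PPh3)2 (5 mol %), THF–toluene, rt; aq NH4Cl
Reagents that add atoms: none
Why: Fukuyama coupling (palladium-catalysed acylation of an arylzinc halide by a thioester) stops at the ketone under neutral conditions, so the α-stereocentre and both silyl ethers should survive.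

Step 8
Reactants: 14 lower-series silyl-protected ketone
Product: 15 (2R,3R)-2-(benzyloxy)-3-[3,4-bis(benzyloxy)-2-hydroxyphenyl]-1-[3,4-bis(benzyloxy)phenyl]-3-[(tert-butyldimethylsilyl)oxy]propan-1-one
Conditions: KHF2, MeOH, rt
Reagents that add atoms: none
Why: Bifluoride in methanol cleaves the aryl silyl ether much faster than the hindered secondary alkyl silyl ether, and the weakly acidic medium avoids epimerisation α to the ketone.

Step 9
Reactants: 15 open 2-hydroxyaryl ketone of the lower series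
Product: 18 (2R,3S,4R)-3,7,8-tris(benzyloxy)-2-[3,4-bis(benzyloxy)phenyl]-4-[(tert-butyldimethylsilyl)oxy]-3,4-dihydro-2H-chromene (2,3-cis-3,4-cis), via cyclic hemiketal 16 (not isolated), via oxocarbenium triflate 17 (not isolated)
Conditions: Et3SiH (5 equiv), Me3SiOTf (0.5 equiv), CH2Cl2, −78 °C; Et3N quench at −78 °C
Reagents that add atoms: none
Why: Acid turns the open ketone 15 into cyclic hemiketal 16 by attack of the ring-A phenol oxygen on the carbonyl carbon (this makes O1–C2) and ionises 16 to the 2-aryl oxocarbenium ion 17, which Et3SiH reduces irreversibly. The closest known reaction type is the silane/Lewis-acid reductive etherification of hydroxy ketones, as used for hemiketal reduction to C-aryl glycosides. One ring, pyran ring C, is closed, in the 6-exo-trig mode at the carbonyl group. C2 is the only new stereocentre and is set by the substrate: the ring-B aryl group stays coplanar with O1=C2 in 17, so A(1,2) strain pushes the 3-benzyloxy group pseudoaxial, the cis 4-silyloxy group lies on the same face, and hydride adds axially to the opposite face, leaving H-2 trans to O-3 and O-4 and the aryl group cis to both. The step needs chemoselectivity for the hemiketal over the benzylic C4–O bond and must not re-ionise the product at C2; the far greater stability of the tertiary, aryl- and oxygen-stabilised cation 17, the silyl group on O-4, −78 °C and a cold Et3N quench should secure this. Because C2 is trigonal in 15, no configuration has to be carried into the step at this carbon.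

Step 10
Reactants: 10 bis-silylated thioester; 19 1-(benzyloxy)-4-bromobenzene
Product: 22 (2R,3R)-2-(benzyloxy)-3-{3,4-bis(benzyloxy)-2-[(tert-butyldimethylsilyl)oxy]phenyl}-1-[4-(benzyloxy)phenyl]-3-[(tert-butyldimethylsilyl)oxy]propan-1-one, via arylmagnesium bromide 20 (not isolated), via arylzinc bromide 21 (not isolated)
Conditions: 19, Mg, THF, 40 °C; ZnBr2, 0 °C; then 10, PdCl2(PPh3)2 (5 mol %), THF–toluene, rt; aq NH4Cl
Reagents that add atoms: none
Why: The same Fukuyama coupling as in step 7 attaches ring B of the upper unit to the common thioester.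

Step 11
Reactants: 22 upper-series silyl-protected ketone
Product: 23 (2R,3R)-2-(benzyloxy)-3-[3,4-bis(benzyloxy)-2-hydroxyphenyl]-1-[4-(benzyloxy)phenyl]-3-[(tert-butyldimethylsilyl)oxy]propan-1-one
Conditions: KHF2, MeOH, rt
Reagents that add atoms: none
Why: Selective cleavage of the aryl silyl ether by bifluoride, as in step 8.

Step 12
Reactants: 23 open 2-hydroxyaryl ketone of the upper series
Product: 26 (2R,3S,4R)-3,7,8-tris(benzyloxy)-2-[4-(benzyloxy)phenyl]-4-[(tert-butyldimethylsilyl)oxy]-3,4-dihydro-2H-chromene (2,3-cis-3,4-cis), via cyclic hemiketal 24 (not isolated), via oxocarbenium triflate 25 (not isolated)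
Conditions: Et3SiH (5 equiv), Me3SiOTf (0.5 equiv), CH2Cl2, −78 °C; Et3N quench at −78 °C
Reagents that add atoms: none
Why: The same reductive cycloetherification as in step 9; hydride should again enter oxocarbenium ion 25 anti to the cis oxygens on C3 and C4 and give the all-cis flavan.

Step 13
Reactants: 26 all-cis upper monomer
Product: 28 (2R,3S,4S)-3,7,8-tris(benzyloxy)-2-[4-(benzyloxy)phenyl]-4-(benzylsulfanyl)-3,4-dihydro-2H-chromene (4β; 3,4-trans), via flavan-4-yl cation triflate 27 (not isolated)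
Conditions: BnSH (3 equiv), Me3SiOTf (0.2 equiv), CH2Cl2, −40 → 0 °C
Reagents that add atoms: phenylmethanethiol, SCc1ccccc1
Why: Acid-catalysed SN1 thiolysis of the activated benzylic silyl ether through the cation of ion pair 27 (stabilised by O1 ortho and the 7-benzyloxy group para), the thiol adding anti to the pseudoaxial 3-benzyloxy group; either C4 epimer would serve because C4 is ionised again in step 14.

Step 14
Reactants: 28 4β-benzylsulfanyl upper unit; 18 silyl-protected lower monomer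
Product: 30 protected nona-O-benzyl 4-O-silyl dimer (upper C4β bonded to lower C6), via flavan-4-yl cation tetrafluoroborate 29 (not isolated)
Conditions: 18 (3 equiv), AgBF4 (2 equiv), 2,6-di-tert-butyl-4-methylpyridine (2 equiv), 4 Å MS, CH2Cl2, −20 → 0 °C, dark; slow addition of 28
Reagents that add atoms: none
Why: Thiophilic activation by monovalent silver ionises the C4–S bond of 28 and delivers the flavan-4-yl cation as its tetrafluoroborate 29 while the silyl-protected C4–O of 18 stays inert; Friedel–Crafts attack by C6 of 18 (para to O1, ortho to the 7-benzyloxy group, the only doubly activated unhindered position) anti to the 3-benzyloxy group should set upper C4 as 4β, with excess 18 and slow addition suppressing self-condensation.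

Step 15
Reactants: 30 protected dimer
Product: 31 nona-O-benzyl dimer with free 4-hydroxyl on the lower unit
Conditions: Bu4NF, AcOH, THF, rt
Reagents that add atoms: none
Why: Fluoride-mediated desilylation buffered with acetic acid frees the lower 4-hydroxyl without base-induced side reactions.

Step 16
Reactants: 31 nona-O-benzyl dimer
Product: 32 epioritin-(4β→6)-melacacidin, CNP0275688.2
Conditions: H2 (1 atm), Pd(OH)2/C, THF–MeOH (1:1), rt
Reagents that add atoms: none
Why: Hydrogenolysis of the nine benzyl ethers under neutral conditions; a free benzylic hydroxyl is cleaved much more slowly than benzyl ethers, so the lower 4-OH should survive if the reaction is stopped at the end of hydrogen uptake.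

**Compound list**

1 | 2,3,4-trihydroxybenzaldehyde | O=Cc1ccc(O)c(O)c1O | starting material
2 | 3,4-bis(benzyloxy)-2-hydroxybenzaldehyde | O=Cc1ccc(OCc5ccccc5)c(OCc5ccccc5)c1O | intermediate
3 | 3,4-bis(benzyloxy)-2-[(tert-butyldimethylsilyl)oxy]benzaldehyde | O=Cc1ccc(OCc5ccccc5)c(OCc5ccccc5)c1O[Si](C)(C)C(C)(C)C | intermediate
4 | (benzyloxy)acetyl chloride | O=C(Cl)COCc1ccccc1 | starting material
5 | ethanethiol | CCS | starting material
6 | S-ethyl 2-(benzyloxy)ethanethioate | CCSC(=O)COCc1ccccc1 | intermediate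
7 | lithium enolate of 6, benzyloxy cis to O–Li | [Li+].CCS/C([O-])=C/OCc1ccccc1 | intermediate (not isolated)
8 | [2-(benzyloxy)-1-(ethylsulfanyl)ethenyl]oxy(trimethyl)silane, benzyloxy cis to silyloxy (E by sequence rules) | CCS/C(O[Si](C)(C)C)=C/OCc1ccccc1 | intermediate
9 | S-ethyl (2R,3R)-2-(benzyloxy)-3-{3,4-bis(benzyloxy)-2-[(tert-butyldimethylsilyl)oxy]phenyl}-3-hydroxypropanethioate (anti) | CCSC(=O)[C@H](OCc5ccccc5)[C@H](O)c1ccc(OCc5ccccc5)c(OCc5ccccc5)c1O[Si](C)(C)C(C)(C)C | intermediate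
10 | S-ethyl (2R,3R)-2-(benzyloxy)-3-{3,4-bis(benzyloxy)-2-[(tert-butyldimethylsilyl)oxy]phenyl}-3-[(tert-butyldimethylsilyl)oxy]propanethioate | CCSC(=O)[C@H](OCc5ccccc5)[C@H](O[Si](C)(C)C(C)(C)C)c1ccc(OCc5ccccc5)c(OCc5ccccc5)c1O[Si](C)(C)C(C)(C)C | intermediate
11 | 1,2-bis(benzyloxy)-4-bromobenzene | Brc1ccc(OCc5ccccc5)c(OCc5ccccc5)c1 | starting material
12 | [3,4-bis(benzyloxy)phenyl]magnesium bromide | Br[Mg]c1ccc(OCc5ccccc5)c(OCc5ccccc5)c1 | intermediate (not isolated)
13 | [3,4-bis(benzyloxy)phenyl]zinc bromide | Br[Zn]c1ccc(OCc5ccccc5)c(OCc5ccccc5)c1 | intermediate (not isolated)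
14 | (2R,3R)-2-(benzyloxy)-3-{3,4-bis(benzyloxy)-2-[(tert-butyldimethylsilyl)oxy]phenyl}-1-[3,4-bis(benzyloxy)phenyl]-3-[(tert-butyldimethylsilyl)oxy]propan-1-one | O=C(c1ccc(OCc5ccccc5)c(OCc5ccccc5)c1)[C@H](OCc5ccccc5)[C@H](O[Si](C)(C)C(C)(C)C)c1ccc(OCc5ccccc5)c(OCc5ccccc5)c1O[Si](C)(C)C(C)(C)C | intermediate
15 | (2R,3R)-2-(benzyloxy)-3-[3,4-bis(benzyloxy)-2-hydroxyphenyl]-1-[3,4-bis(benzyloxy)phenyl]-3-[(tert-butyldimethylsilyl)oxy]propan-1-one | O=C(c1ccc(OCc5ccccc5)c(OCc5ccccc5)c1)[C@H](OCc5ccccc5)[C@H](O[Si](C)(C)C(C)(C)C)c1ccc(OCc5ccccc5)c(OCc5ccccc5)c1O | intermediate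
16 | cyclic hemiketal of 15 (2-hydroxyflavan, both C2 epimers, 3,4-cis) | c1cc2c(c(OCc5ccccc5)c1OCc5ccccc5)OC(O)(c1ccc(OCc5ccccc5)c(OCc5ccccc5)c1)[C@H](OCc5ccccc5)[C@@H]2O[Si](C)(C)C(C)(C)C | intermediate (not isolated)
17 | 2-aryl oxocarbenium (3,4-dihydrochromenylium) triflate from 16 | c1cc2c(c(OCc5ccccc5)c1OCc5ccccc5)[O+]=C(c1ccc(OCc5ccccc5)c(OCc5ccccc5)c1)[C@H](OCc5ccccc5)[C@@H]2O[Si](C)(C)C(C)(C)C.[O-]S(=O)(=O)C(F)(F)F | intermediate (not isolated)
18 | (2R,3S,4R)-3,7,8-tris(benzyloxy)-2-[3,4-bis(benzyloxy)phenyl]-4-[(tert-butyldimethylsilyl)oxy]-3,4-dihydro-2H-chromene (all-cis, protected melacacidin) | c1cc2c(c(OCc5ccccc5)c1OCc5ccccc5)O[C@H](c1ccc(OCc5ccccc5)c(OCc5ccccc5)c1)[C@H](OCc5ccccc5)[C@@H]2O[Si](C)(C)C(C)(C)C | intermediate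
19 | 1-(benzyloxy)-4-bromobenzene | Brc1ccc(OCc5ccccc5)cc1 | starting material
20 | [4-(benzyloxy)phenyl]magnesium bromide | Br[Mg]c1ccc(OCc5ccccc5)cc1 | intermediate (not isolated)
21 | [4-(benzyloxy)phenyl]zinc bromide | Br[Zn]c1ccc(OCc5ccccc5)cc1 | intermediate (not isolated)
22 | (2R,3R)-2-(benzyloxy)-3-{3,4-bis(benzyloxy)-2-[(tert-butyldimethylsilyl)oxy]phenyl}-1-[4-(benzyloxy)phenyl]-3-[(tert-butyldimethylsilyl)oxy]propan-1-one | O=C(c1ccc(OCc5ccccc5)cc1)[C@H](OCc5ccccc5)[C@H](O[Si](C)(C)C(C)(C)C)c1ccc(OCc5ccccc5)c(OCc5ccccc5)c1O[Si](C)(C)C(C)(C)C | intermediate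
23 | (2R,3R)-2-(benzyloxy)-3-[3,4-bis(benzyloxy)-2-hydroxyphenyl]-1-[4-(benzyloxy)phenyl]-3-[(tert-butyldimethylsilyl)oxy]propan-1-one | O=C(c1ccc(OCc5ccccc5)cc1)[C@H](OCc5ccccc5)[C@H](O[Si](C)(C)C(C)(C)C)c1ccc(OCc5ccccc5)c(OCc5ccccc5)c1O | intermediate
24 | cyclic hemiketal of 23 (2-hydroxyflavan, both C2 epimers, 3,4-cis) | c1cc2c(c(OCc5ccccc5)c1OCc5ccccc5)OC(O)(c1ccc(OCc5ccccc5)cc1)[C@H](OCc5ccccc5)[C@@H]2O[Si](C)(C)C(C)(C)C | intermediate (not isolated)
25 | 2-aryl oxocarbenium (3,4-dihydrochromenylium) triflate from 24 | c1cc2c(c(OCc5ccccc5)c1OCc5ccccc5)[O+]=C(c1ccc(OCc5ccccc5)cc1)[C@H](OCc5ccccc5)[C@@H]2O[Si](C)(C)C(C)(C)C.[O-]S(=O)(=O)C(F)(F)F | intermediate (not isolated)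
26 | (2R,3S,4R)-3,7,8-tris(benzyloxy)-2-[4-(benzyloxy)phenyl]-4-[(tert-butyldimethylsilyl)oxy]-3,4-dihydro-2H-chromene (all-cis) | c1cc2c(c(OCc5ccccc5)c1OCc5ccccc5)O[C@H](c1ccc(OCc5ccccc5)cc1)[C@H](OCc5ccccc5)[C@@H]2O[Si](C)(C)C(C)(C)C | intermediate
27 | 2,3-cis-3,7,8-tris(benzyloxy)-2-[4-(benzyloxy)phenyl]-3,4-dihydro-2H-chromen-4-ylium trifluoromethanesulfonate (flavan-4-yl cation triflate; C2 and C3 as in 26) | c1cc2c(c(OCc5ccccc5)c1OCc5ccccc5)O[C@H](c1ccc(OCc5ccccc5)cc1)[C@H](OCc5ccccc5)[CH+]2.[O-]S(=O)(=O)C(F)(F)F | intermediate (not isolated)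
28 | (2R,3S,4S)-3,7,8-tris(benzyloxy)-2-[4-(benzyloxy)phenyl]-4-(benzylsulfanyl)-3,4-dihydro-2H-chromene (2,3-cis-3,4-trans, 4β) | c1cc2c(c(OCc5ccccc5)c1OCc5ccccc5)O[C@H](c1ccc(OCc5ccccc5)cc1)[C@H](OCc5ccccc5)[C@H]2SCc5ccccc5 | intermediate
29 | 2,3-cis-3,7,8-tris(benzyloxy)-2-[4-(benzyloxy)phenyl]-3,4-dihydro-2H-chromen-4-ylium tetrafluoroborate (flavan-4-yl cation tetrafluoroborate; C2 and C3 as in 28) | c1cc2c(c(OCc5ccccc5)c1OCc5ccccc5)O[C@H](c1ccc(OCc5ccccc5)cc1)[C@H](OCc5ccccc5)[CH+]2.F[B-](F)(F)F | intermediate (not isolated)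
30 | protected dimer: nona-O-benzyl, lower 4-O-tert-butyldimethylsilyl; upper 2,3-cis-3,4-trans unit bonded from C4 (4β) to C6 of the all-cis lower unit; configuration as in 32 | C(c5ccccc5)Oc1ccc([C@H]2Oc3c(ccc(OCc5ccccc5)c3OCc5ccccc5)[C@H](c3cc4c(c(OCc5ccccc5)c3OCc5ccccc5)O[C@H](c3ccc(OCc5ccccc5)c(OCc5ccccc5)c3)[C@H](OCc5ccccc5)[C@@H]4O[Si](C)(C)C(C)(C)C)[C@H]2OCc5ccccc5)cc1 | intermediate
31 | nona-O-benzyl dimer with free lower 4-hydroxyl; configuration as in 32 | C(c5ccccc5)Oc1ccc([C@H]2Oc3c(ccc(OCc5ccccc5)c3OCc5ccccc5)[C@H](c3cc4c(c(OCc5ccccc5)c3OCc5ccccc5)O[C@H](c3ccc(OCc5ccccc5)c(OCc5ccccc5)c3)[C@H](OCc5ccccc5)[C@@H]4O)[C@H]2OCc5ccccc5)cc1 | intermediate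
32 | epioritin-(4β→6)-melacacidin: (2R,3R,4S)-2,3-cis-3,4-trans-7,8,4'-trihydroxyflavan-3-ol bonded from C4 to C6 of (2R,3R,4R)-2,3-cis-3,4-cis-3',4',7,8-tetrahydroxyflavan-3,4-diol | Oc1ccc([C@H]2Oc3c(ccc(O)c3O)[C@H](c3cc4c(c(O)c3O)O[C@H](c3ccc(O)c(O)c3)[C@H](O)[C@@H]4O)[C@H]2O)cc1 | target

**Step count and risks**

Total steps: 16. Longest linear sequence: 11 steps (steps 1, 2, 5, 6, 10, 11, 12, 13, 14, 15, 16).

Step 9 (key step). Hydride may be delivered to the wrong face of oxocarbenium ion 17, or the product may re-ionise at C2 and be reduced further. The fallback sets out from 15 and replaces the cation reduction by a stereospecific displacement. Chelation-controlled reduction of the ketone (Zn(BH4)2, Et2O, −20 °C; zinc bridges the carbonyl and α-benzyloxy oxygens) should give the anti benzylic alcohol F1. A Mitsunobu cycloetherification (PPh3, DIAD, THF, 0 °C) then closes O1–C2 by SN2 displacement with inversion, which turns the anti relationship into the 2,3-cis flavan and comes back to the route at 18.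

Step 5. The chiral tin Lewis acid may give poor face selectivity or poor anti/syn selectivity with this hindered, electron-rich aldehyde. The fallback sets out from 3 and replaces catalyst control by auxiliary control. (S)-4-Benzyl-1,3-oxazolidin-2-one is N-acylated with 4 (BuLi, THF, −78 °C) to the glycolyl imide F2. Its MgCl2-catalysed direct anti-aldol addition to 3 (MgCl2, Et3N, Me3SiCl, EtOAc, rt; then citric acid, MeOH) should give the anti adduct F3, the chelated Z-enolate reacting on the face remote from the benzyl group of the auxiliary. Silylation (tBuMe2SiOTf, 2,6-lutidine, CH2Cl2) gives the silyl ether F4, and LiSEt (THF, 0 °C) displaces the auxiliary and comes back to the route at 10.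

Step 14. The cation may be consumed by self-condensation of the electrophile, or be captured too slowly by the only moderately nucleophilic ring A of 18. The fallback sets out from 26 and caps C6 of the electrophile with bromine. Bromination (N-bromosuccinimide, CH2Cl2, −20 °C) should give the 6-bromo flavan F5, and thiolysis as in step 13 the 6-bromo sulfide F6. Coupling with 18 under AgBF4 and 2,6-di-tert-butyl-4-methylpyridine as in step 14, now possible near 1:1 stoichiometry, should give the bromo dimer F7, and Bu4NF–AcOH the alcohol F8. Hydrogenolysis (H2, Pd(OH)2/C, Et3N, THF–MeOH) removes the bromine together with the benzyl groups and comes back to the route at 32.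

**Further compounds**

F1 | step 9 | (1S,2S,3R)-2-(benzyloxy)-3-[3,4-bis(benzyloxy)-2-hydroxyphenyl]-1-[3,4-bis(benzyloxy)phenyl]-3-[(tert-butyldimethylsilyl)oxy]propan-1-ol | O[C@@H](c1ccc(OCc5ccccc5)c(OCc5ccccc5)c1)[C@H](OCc5ccccc5)[C@H](O[Si](C)(C)C(C)(C)C)c1ccc(OCc5ccccc5)c(OCc5ccccc5)c1O
F2 | step 5 | (4S)-4-benzyl-3-[(benzyloxy)acetyl]-1,3-oxazolidin-2-one | O=C(COCc1ccccc1)N1[C@@H](Cc2ccccc2)COC1=O
F3 | step 5 | (4S)-4-benzyl-3-[(2R,3R)-2-(benzyloxy)-3-{3,4-bis(benzyloxy)-2-[(tert-butyldimethylsilyl)oxy]phenyl}-3-hydroxypropanoyl]-1,3-oxazolidin-2-one | O=C([C@H](OCc5ccccc5)[C@H](O)c1ccc(OCc5ccccc5)c(OCc5ccccc5)c1O[Si](C)(C)C(C)(C)C)N1[C@@H](Cc2ccccc2)COC1=O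
F4 | step 5 | (4S)-4-benzyl-3-[(2R,3R)-2-(benzyloxy)-3-{3,4-bis(benzyloxy)-2-[(tert-butyldimethylsilyl)oxy]phenyl}-3-[(tert-butyldimethylsilyl)oxy]propanoyl]-1,3-oxazolidin-2-one | O=C([C@H](OCc5ccccc5)[C@H](O[Si](C)(C)C(C)(C)C)c1ccc(OCc5ccccc5)c(OCc5ccccc5)c1O[Si](C)(C)C(C)(C)C)N1[C@@H](Cc2ccccc2)COC1=O
F5 | step 14 | (2R,3S,4R)-3,7,8-tris(benzyloxy)-2-[4-(benzyloxy)phenyl]-6-bromo-4-[(tert-butyldimethylsilyl)oxy]-3,4-dihydro-2H-chromene | Brc1cc2c(c(OCc5ccccc5)c1OCc5ccccc5)O[C@H](c1ccc(OCc5ccccc5)cc1)[C@H](OCc5ccccc5)[C@@H]2O[Si](C)(C)C(C)(C)C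
F6 | step 14 | (2R,3S,4S)-3,7,8-tris(benzyloxy)-2-[4-(benzyloxy)phenyl]-4-(benzylsulfanyl)-6-bromo-3,4-dihydro-2H-chromene | Brc1cc2c(c(OCc5ccccc5)c1OCc5ccccc5)O[C@H](c1ccc(OCc5ccccc5)cc1)[C@H](OCc5ccccc5)[C@H]2SCc5ccccc5
F7 | step 14 | 6-bromo analogue of 30 (bromine on C6 of the upper unit) | C(c5ccccc5)Oc1ccc([C@H]2Oc3c(cc(Br)c(OCc5ccccc5)c3OCc5ccccc5)[C@H](c3cc4c(c(OCc5ccccc5)c3OCc5ccccc5)O[C@H](c3ccc(OCc5ccccc5)c(OCc5ccccc5)c3)[C@H](OCc5ccccc5)[C@@H]4O[Si](C)(C)C(C)(C)C)[C@H]2OCc5ccccc5)cc1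
F8 | step 14 | 6-bromo analogue of 31 (bromine on C6 of the upper unit) | C(c5ccccc5)Oc1ccc([C@H]2Oc3c(cc(Br)c(OCc5ccccc5)c3OCc5ccccc5)[C@H](c3cc4c(c(OCc5ccccc5)c3OCc5ccccc5)O[C@H](c3ccc(OCc5ccccc5)c(OCc5ccccc5)c3)[C@H](OCc5ccccc5)[C@@H]4O)[C@H]2OCc5ccccc5)cc1
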